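**Remark (assumption).** (S)-(+)-Terpinen-4-ol is taken to be available in high enantiomeric purity. Its carbinol carbon becomes C4 of the target and no bond to it is made or broken.

## Analysis of the target

The target 23 is the 3,4-dimethoxybenzoate of a daucane diol. A five-membered ring (C1–C5) and a seven-membered ring (C1, C5–C10) share the C1–C5 bond. Numbering used here: C1 is the quaternary fusion carbon (methyl C15), C2 and C3 are CH2, C4 carries OH and isopropyl, C5 is the fusion CH, C6 carries the ester, C7 is CH2, C8 (methyl C14)=C9 is the alkene, C10 is CH2.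

The four stereocentres are contiguous (1S,4R,5R,6R). C15 lies on one face (β); H5, the C4 oxygen and the C6 oxygen lie on the other (α). The fusion is therefore trans, and isopropyl, C6 and C15 are all cis on the five-membered ring. This is a crowded array that thermodynamic control will not favour.

Sensitive points are the tertiary alcohol at C4 (allylic or β to a carbonyl in most precursors), the C8=C9 alkene (it moves into conjugation as soon as C6 is a ketone) and the aryl ester (lost to any hydride reagent). The hard parts are the quaternary C1 at the ring fusion, the seven-membered ring, and delivering H to C5 on the face of the C4 oxygen.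

The feature that invites the key step: in the seven-membered ring, C8=C9 and the C5–C6 bond are 1,4-related across C7, and the ring is closed by the sp3 pair C10–C1. With C5=C6 as a second alkene the ring is a cyclohepta-1,4-diene, the product of a divinylcyclopropane rearrangement that forms C1–C10. C14 can then be the ester carbon of a vinylcarbenoid. The remaining piece (C1–C7, C15, isopropyl, C4–O) maps onto ring-contracted terpinen-4-ol.

## Retrosynthetic reasoning

**C6–O acyl bond (23 ⇒ 21 + 22).** The ester is cut first because it would not survive the hydride steps. Forward, the secondary C6 hydroxyl of 21 must be acylated with 22 in the presence of the tertiary C4 hydroxyl, which is flanked by isopropyl and should not react.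

**C6–O and C5–H together (21 ⇒ 18).** Both bonds lie on the face of the C4 oxygen. In dienol 18 the fold of the seven-membered ring puts C8–C10 under that face of C5=C6, so a free reagent would attack from the C15 face and give the cis-fused epimer. The two atoms are therefore delivered from O4 itself: a hydridosilyl tether adds Si to C6 and H to C5 syn, and oxidation turns C–Si into C–OH with retention. This sets two stereocentres in one operation and leaves C8=C9 alone.

**C14 oxidation level (18 ⇒ 17 ⇒ 15 ⇒ 14).** The C8 methyl is traced back to the ester that a donor/acceptor carbenoid needs. Two hydride steps (ester to allylic alcohol, allylic alcohol to methyl) and a desilylation are the price.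

**Key disconnection, C7–C8 and C1–C10 (14 ⇒ 13 ⇒ 7 + 12).** The seven-membered ring is cut into a four-carbon piece (C8, C9, C10, C14 = diazoester 12) and the eleven-carbon diene 7. Forward, a rhodium vinylcarbenoid cyclopropanates the vinyl group of 7 (bonds C7–C8 and C6–C8), and the cis-divinylcyclopropane 13 rearranges (C6–C8 breaks, C1–C10 forms). The ring, the quaternary C1 and both ring alkenes appear in one operation. No other cut gives two pieces of which one is a commodity-derived chiral building block and the other a three-step reagent. The step must be site-selective, cis-selective and face-selective.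

**Diene (7 ⇒ 6 ⇒ 4 ⇒ 2 ⇒ 1).** Methylenation of enal 6; 6 by ozonolysis of the ring alkene and aldol condensation of keto aldehyde 4 (ring contraction six to five); 2 is the silyl ether of 1. The silyl group keeps the hydroxyl out of the carbenoid step and makes it the poorer leaving group in the condensation.

**Diazoester (12 ⇒ 10 ⇒ 9 ⇒ 8).** Diazo transfer, ketone reduction and dehydration from methyl acetoacetate 8.

## Alternatives that were turned down

**Alternative 1:** the textbook route. Disconnection at C8=C9; forward key step is ring-closing metathesis of diene A1 to give 21 directly. Turned down because the metathesis forms one C=C bond and no stereocentre. All four stereocentres, including the crowded cis array, would have to be built on a monocyclic cyclopentane (conjugate allylation at C1, controlled protonation at C5, 1,2-induction in a methallyl addition at C6). That costs at least five more linear steps, each with its own selectivity question.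

**Alternative 2:** disconnection at C4–C5; forward key step is intramolecular aldol addition of the C5 enolate of cycloheptenone A2 to its isopropyl ketone. Turned down because a chelated transition state places the C4 oxygen cis to C6, the opposite of the relation in 23. The reaction is also reversible, so the less crowded epimers win. Enolisation toward C7 pulls C8=C9 into conjugation. Finally, the quaternary C1 of A2 would need its own enantioselective construction.

**Alternative 3:** late single-atom insertion. Disconnection of C7 from C6 and C8; forward key step is ring expansion of hydrindenone A3 with a silyl diazomethane and a Lewis acid. Turned down for three reasons. The vinyl carbon C8 must migrate in preference to the alkyl carbon C5, and the diazo compound can add across the enone instead. A3 is a β-hydroxy ketone that can undergo retro-aldol cleavage under the Lewis acid. A3 also contains the same three stereocentres as 21, with C5 epimerisable, so nothing is simplified.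

Key step: step 8

## Route

Step 1
Reactants: 1 (S)-(+)-terpinen-4-ol
Product: 2 triethyl{[(1S)-4-methyl-1-(propan-2-yl)cyclohex-3-en-1-yl]oxy}silane
Conditions: Et3SiOTf, 2,6-lutidine, CH2Cl2, −78 → 0 °C
Reagents that add atoms: triethylsilyl trifluoromethanesulfonate, CC[Si](CC)(CC)OS(=O)(=O)C(F)(F)F
Why: Silylation of a hindered tertiary alcohol with a silyl triflate; the ether keeps the hydroxyl out of O–H insertion in step 8 and makes it the poorer leaving group in step 3.

Step 2
Reactants: 2 silyl ether
Product: 4 (3S)-6-oxo-3-(propan-2-yl)-3-[(triethylsilyl)oxy]heptanal, via ozonide 3 (not isolated)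
Conditions: O3, CH2Cl2, −78 °C; then PPh3, −78 °C → rt
Reagents that add atoms: ozone, [O-][O+]=O
Why: Ozonolysis with reductive work-up cleaves the only C=C bond to the keto aldehyde; the stereocentre is not touched.

Step 3
Reactants: 4 keto aldehyde
Product: 6 (5R)-2-methyl-5-(propan-2-yl)-5-[(triethylsilyl)oxy]cyclopent-1-ene-1-carbaldehyde, via aldol adduct 5 (not isolated)
Conditions: piperidine (0.2 equiv), AcOH (0.2 equiv), benzene, 60 °C
Reagents that add atoms: none
Why: Amine-catalysed intramolecular aldol condensation (the enamine of the aldehyde adds to the methyl ketone and closes the five-membered ring), the usual ring contraction of 1-methylcyclohexenes to 2-methylcyclopent-1-enecarbaldehydes. Water should be lost from the new free tertiary hydroxyl and not from the silyl ether, which is the poorer leaving group.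

Step 4
Reactants: 6 enal
Product: 7 {[(1R)-2-ethenyl-3-methyl-1-(propan-2-yl)cyclopent-2-en-1-yl]oxy}triethylsilane
Conditions: Ph3PCH3Br, KOtBu, THF, 0 °C → rt
Reagents that add atoms: methyltriphenylphosphonium bromide, C[P+](c1ccccc1)(c1ccccc1)c1ccccc1.[Br-]
Why: Wittig methylenation; the small unstabilised ylide should add 1,2 even to this hindered conjugated aldehyde.

Step 5
Reactants: 8 methyl acetoacetate
Product: 9 methyl 2-diazo-3-oxobutanoate
Conditions: 4-acetamidobenzenesulfonyl azide, Et3N, MeCN, 0 °C → rt
Reagents that add atoms: 4-acetamidobenzenesulfonyl azide, CC(=O)Nc1ccc(cc1)S(=O)(=O)N=[N+]=[N-]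
Why: Regitz diazo transfer to an active methylene compound.

Step 6
Reactants: 9 diazo keto ester
Product: 10 methyl 2-diazo-3-hydroxybutanoate (racemic)
Conditions: NaBH4, MeOH, 0 °C
Reagents that add atoms: none
Why: Borohydride reduction of the ketone; ester and diazo group are left alone, and the new centre is removed again in step 7.

Step 7
Reactants: 10 diazo alcohol
Product: 12 methyl 2-diazobut-3-enoate, via dichlorophosphate 11 (not isolated)
Conditions: POCl3, Et3N, CH2Cl2, 0 °C; cold pentane solution used at once
Reagents that add atoms: none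
Why: Dehydration through the dichlorophosphate (E2 with triethylamine); the vinyldiazoacetate closes to a pyrazole on standing, so it is made immediately before step 8.

Step 8
Reactants: 7 diene; 12 methyl 2-diazobut-3-enoate (3 equiv)
Product: 14 methyl (3R,8aS)-8a-methyl-3-(propan-2-yl)-3-[(triethylsilyl)oxy]-1,2,3,5,8,8a-hexahydroazulene-6-carboxylate, via cyclopropane 13 (not isolated)
Conditions: Rh2(R-DOSP)4 (dirhodium tetrakis[(R)-N-(4-dodecylbenzenesulfonyl)prolinate], 1 mol%), slow addition of 12, hexanes, −40 °C → rt; then toluene, 80 °C
Reagents that add atoms: none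
Why: The divalent rhodium catalyst turns 12 into a donor/acceptor vinylcarbenoid, which cyclopropanates the terminal vinyl group of 7 (C6=C7) end-on at C7; the tetrasubstituted ring alkene is inert to this bulky electrophile. As usual for such carbenoids, the carbenoid vinyl group ends up cis to the alkene substituent, which gives the cis-divinylcyclopropane 13. 13 then undergoes a [3,3] sigmatropic (divinylcyclopropane-Cope) shift through the only possible boat transition state: C6–C8 breaks and C1–C10 forms, so the seven-membered ring closes by expansion of the three-membered ring and not by an end-to-end cyclisation. The closest known reaction type is the tandem rhodium-vinylcarbenoid cyclopropanation/Cope rearrangement (formal (4+3) cycloaddition) of 1-vinyl-2-methylcycloalkenes, which is established to create methyl-bearing quaternary ring-fusion carbons. The new stereocentre C1 is fixed by the configuration at C6 of 13, because in the boat the cyclopentene can offer only one face to C10; the (6R,8R) cyclopropane leads to 1S. C6 is set by the catalyst: the R ligand is chosen because its known sense of induction (the one that gives the (1R,2R) vinylcyclopropane from styrene) corresponds to this cyclopropane. The resident C4 centre is three bonds from C7 and points away from the forming bond, so the catalyst and not the substrate should decide, and the C1 epimer would be a separable diastereomer. The step needs site selectivity (vinyl over ring alkene and over O–H insertion, hence the silyl ether), cis selectivity and face selectivity; warming in toluene drives the Cope shift, which the inward C15 methyl slows.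

Step 9
Reactants: 14 diene ester
Product: 15 {(3R,8aS)-8a-methyl-3-(propan-2-yl)-3-[(triethylsilyl)oxy]-1,2,3,5,8,8a-hexahydroazulen-6-yl}methanol
Conditions: i-Bu2AlH (2.5 equiv), CH2Cl2, −78 → 0 °C
Reagents that add atoms: none
Why: 1,2-Reduction of a conjugated ester to the allylic alcohol by an aluminium hydride; the silyl ether and both alkenes are inert.

Step 10
Reactants: 15 allylic alcohol
Product: 17 triethyl{[(3R,8aS)-6,8a-dimethyl-3-(propan-2-yl)-1,2,3,5,8,8a-hexahydroazulen-3-yl]oxy}silane, via sulfate 16 (not isolated)
Conditions: SO3·pyridine, THF, 0 °C → rt; then LiAlH4, 0 °C → rt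
Reagents that add atoms: none
Why: Deoxygenation of a primary allylic alcohol through its sulfate monoester and SN2 hydride displacement; attack at the CH2 should be faster than attack at C9, so C8=C9 stays in place.

Step 11
Reactants: 17 silyl ether
Product: 18 (3R,8aS)-6,8a-dimethyl-3-(propan-2-yl)-1,2,3,5,8,8a-hexahydroazulen-3-ol
Conditions: Bu4NF, THF, rt → 40 °C
Reagents that add atoms: none
Why: Fluoride cleavage of the triethylsilyl ether; the neutral conditions spare the tertiary allylic alcohol.

Step 12
Reactants: 18 dienol
Product: 21 (3R,3aR,4R,8aS)-6,8a-dimethyl-3-(propan-2-yl)-1,2,3,3a,4,5,8,8a-octahydroazulene-3,4-diol, via silyl ether 19 (not isolated), via oxasilolane 20 (not isolated)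
Conditions: HMe2SiCl, Et3N, DMAP (cat.), CH2Cl2, 0 °C → rt; filter, evaporate; Pt2(dvtms)3 (dvtms = 1,3-divinyltetramethyldisiloxane, 1 mol%), toluene, 60 °C; then KF, KHCO3, 30% H2O2, THF–MeOH, 40 °C
Reagents that add atoms: hydrogen peroxide, OO
Why: Intramolecular hydrosilylation of an allylic alcohol hydrosilyl ether (5-endo, zerovalent platinum catalyst) adds Si to C6 and H to C5 syn and only on the face that the O4 tether can reach; this sets C5 (trans fusion) and C6. Tamao–Fleming oxidation then replaces Si by OH with retention. The tether also makes the step selective for C5=C6 over C8=C9.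

Step 13
Reactants: 21 diol; 22 3,4-dimethoxybenzoyl chloride
Product: 23 (3R,3aR,4R,8aS)-3-hydroxy-6,8a-dimethyl-3-(propan-2-yl)-1,2,3,3a,4,5,8,8a-octahydroazulen-4-yl 3,4-dimethoxybenzoate
Conditions: 22 (1.2 equiv), Et3N, DMAP (cat.), CH2Cl2, 0 °C → rt
Reagents that add atoms: none
Why: DMAP-catalysed acylation; the secondary equatorial C6 hydroxyl reacts, the tertiary C4 hydroxyl next to isopropyl should not.

## Compound list

1 | (S)-(+)-terpinen-4-ol, (1S)-4-methyl-1-(propan-2-yl)cyclohex-3-en-1-ol | CC1=CC[C@](O)(C(C)C)CC1 | starting material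
2 | triethyl{[(1S)-4-methyl-1-(propan-2-yl)cyclohex-3-en-1-yl]oxy}silane | CC1=CC[C@](O[Si](CC)(CC)CC)(C(C)C)CC1 | intermediate
3 | ozonide (1,2,4-trioxolane) of 2, new centres as formed | CC12CC[C@@](O[Si](CC)(CC)CC)(C(C)C)CC(OO1)O2 | intermediate (not isolated)
4 | (3S)-6-oxo-3-(propan-2-yl)-3-[(triethylsilyl)oxy]heptanal | O=CC[C@](O[Si](CC)(CC)CC)(C(C)C)CCC(C)=O | intermediate
5 | (5R)-2-hydroxy-2-methyl-5-(propan-2-yl)-5-[(triethylsilyl)oxy]cyclopentane-1-carbaldehyde, mixture at C1 and C2 | O=CC1C(C)(O)CC[C@@]1(O[Si](CC)(CC)CC)C(C)C | intermediate (not isolated)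
6 | (5R)-2-methyl-5-(propan-2-yl)-5-[(triethylsilyl)oxy]cyclopent-1-ene-1-carbaldehyde | O=CC1=C(C)CC[C@@]1(O[Si](CC)(CC)CC)C(C)C | intermediate
7 | {[(1R)-2-ethenyl-3-methyl-1-(propan-2-yl)cyclopent-2-en-1-yl]oxy}triethylsilane | C=CC1=C(C)CC[C@@]1(O[Si](CC)(CC)CC)C(C)C | intermediate
8 | methyl acetoacetate | COC(=O)CC(C)=O | starting material
9 | methyl 2-diazo-3-oxobutanoate | COC(=O)C(=[N+]=[N-])C(C)=O | intermediate
10 | methyl 2-diazo-3-hydroxybutanoate (racemic) | COC(=O)C(=[N+]=[N-])C(C)O | intermediate
11 | methyl 2-diazo-3-[(dichlorophosphoryl)oxy]butanoate | COC(=O)C(=[N+]=[N-])C(C)OP(=O)(Cl)Cl | intermediate (not isolated)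
12 | methyl 2-diazobut-3-enoate | COC(=O)C(=[N+]=[N-])C=C | intermediate
13 | methyl (1R,2R)-1-ethenyl-2-{(5R)-2-methyl-5-(propan-2-yl)-5-[(triethylsilyl)oxy]cyclopent-1-en-1-yl}cyclopropane-1-carboxylate | COC(=O)[C@@]1(C=C)C[C@@H]1C2=C(C)CC[C@@]2(O[Si](CC)(CC)CC)C(C)C | intermediate (not isolated)
14 | methyl (3R,8aS)-8a-methyl-3-(propan-2-yl)-3-[(triethylsilyl)oxy]-1,2,3,5,8,8a-hexahydroazulene-6-carboxylate | COC(=O)C1=CC[C@]2(C)CC[C@@](O[Si](CC)(CC)CC)(C(C)C)C2=CC1 | intermediate
15 | {(3R,8aS)-8a-methyl-3-(propan-2-yl)-3-[(triethylsilyl)oxy]-1,2,3,5,8,8a-hexahydroazulen-6-yl}methanol | OCC1=CC[C@]2(C)CC[C@@](O[Si](CC)(CC)CC)(C(C)C)C2=CC1 | intermediate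
16 | pyridinium {(3R,8aS)-8a-methyl-3-(propan-2-yl)-3-[(triethylsilyl)oxy]-1,2,3,5,8,8a-hexahydroazulen-6-yl}methyl sulfate | [O-]S(=O)(=O)OCC1=CC[C@]2(C)CC[C@@](O[Si](CC)(CC)CC)(C(C)C)C2=CC1.c1cc[nH+]cc1 | intermediate (not isolated)
17 | triethyl{[(3R,8aS)-6,8a-dimethyl-3-(propan-2-yl)-1,2,3,5,8,8a-hexahydroazulen-3-yl]oxy}silane | CC1=CC[C@]2(C)CC[C@@](O[Si](CC)(CC)CC)(C(C)C)C2=CC1 | intermediate
18 | (3R,8aS)-6,8a-dimethyl-3-(propan-2-yl)-1,2,3,5,8,8a-hexahydroazulen-3-ol | CC1=CC[C@]2(C)CC[C@@](O)(C(C)C)C2=CC1 | intermediate
19 | dimethylsilyl ether of 18 | CC1=CC[C@]2(C)CC[C@@](O[SiH](C)C)(C(C)C)C2=CC1 | intermediate (not isolated)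
20 | oxasilolane in which SiMe2 links O4 and C6 (Si and H5 on the face of O4) | C[Si]1(C)[C@@H]2CC(C)=CC[C@]3(C)CC[C@@](O1)(C(C)C)[C@@H]23 | intermediate (not isolated)
21 | (3R,3aR,4R,8aS)-6,8a-dimethyl-3-(propan-2-yl)-1,2,3,3a,4,5,8,8a-octahydroazulene-3,4-diol | O[C@@H]1CC(C)=CC[C@]2(C)CC[C@@](O)(C(C)C)[C@@H]12 | intermediate
22 | 3,4-dimethoxybenzoyl chloride | COc1ccc(cc1OC)C(Cl)=O | starting material
23 | (3R,3aR,4R,8aS)-3-hydroxy-6,8a-dimethyl-3-(propan-2-yl)-1,2,3,3a,4,5,8,8a-octahydroazulen-4-yl 3,4-dimethoxybenzoate | COc1ccc(C(=O)O[C@@H]2CC(C)=CC[C@]3(C)CC[C@@](O)(C(C)C)[C@@H]23)cc1OC | target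

## Step count and least certain steps

Total: 13 steps. Longest linear sequence: 10 steps (1–4 and 8–13); steps 5–7 are the side branch to 12.

**Step 8 (key step).** Three things may go wrong. Facial control in the cyclopropanation may be poor if the bias of the C4 centre opposes the catalyst. The Cope shift is slowed by the inward C15 methyl, which may allow reversible homolytic opening of the doubly allylic cyclopropane bond and so erode the relay from C6 to C1. The diazoester may be lost to pyrazole formation or carbene dimerisation before it is trapped.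

**Step 12.** The C5=C6 alkene is trisubstituted and sits between two fully substituted carbons, so insertion at platinum may be slow. The oxasilolane 20 is trans-fused to the cyclopentane and strained. Alkene isomerisation or intermolecular hydrosilylation may compete.
Fallback, from 14 back to 21, which uses the open (C15) face for oxygen and then brings H to C5 anti to it:
- Epoxidation of 14 with mCPBA (NaHCO3, CH2Cl2, 0 °C; the enoate is inert) should give the epoxide F1 on the convex face.
- Homolytic opening with Cp2TiCl (trivalent titanium, from Cp2TiCl2 and Zn) and 1,4-cyclohexadiene gives the tertiary C5 radical, which takes H anti to the titanium alkoxide; this gives the alcohol F2 with H5 on the O4 face and the C6 hydroxyl on the C15 face.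
- i-Bu2AlH gives the diol F3.
- SO3·pyridine reacts only with the primary allylic hydroxyl to give the sulfate F4, and LiAlH4 gives the methyl compound F5.
- Dess–Martin periodinane gives the ketone F6.
- SmI2 (divalent samarium) with H2O and Et3N should give the more stable equatorial alcohol F7.
- Bu4NF returns at 21.

**Step 3.** The silyloxy group may be eliminated from the β-silyloxy aldehyde instead of the new hydroxyl, and the sensitive keto aldehyde may self-condense.
Fallback, from 4 back to 6, which separates C–C bond formation from dehydration: L-proline in DMSO at room temperature should stop at the aldol adduct 5, which is isolated. The Burgess reagent (methyl N-(triethylammoniosulfonyl)carbamate) then activates and removes only the free tertiary hydroxyl. This fallback makes no compound outside the list.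

**Step 10.** Hydride may attack C9 with allylic transposition to an exocyclic methylene compound, or the allylic sulfate may ionise and eliminate to a triene.
Fallback, from 15 back to 17, through a π-allyl complex instead of a direct displacement: methyl chloroformate and pyridine give the allylic carbonate F8. Pd(PPh3)4 (zerovalent palladium) with LiEt3BH in THF should deliver hydride to the less hindered CH2 terminus and give 17.

## Further compounds

F1 | step 12 | 5,6-epoxide of 14 with the oxirane oxygen on the face of C15 | COC(=O)C1=CC[C@]2(C)CC[C@@](O[Si](CC)(CC)CC)(C(C)C)[C@@]23O[C@H]3C1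
F2 | step 12 | methyl (3R,3aR,4S,8aS)-4-hydroxy-8a-methyl-3-(propan-2-yl)-3-[(triethylsilyl)oxy]-1,2,3,3a,4,5,8,8a-octahydroazulene-6-carboxylate | O[C@H]1CC(C(=O)OC)=CC[C@]2(C)CC[C@@](O[Si](CC)(CC)CC)(C(C)C)[C@@H]12
F3 | step 12 | (3R,3aR,4S,8aS)-6-(hydroxymethyl)-8a-methyl-3-(propan-2-yl)-3-[(triethylsilyl)oxy]-1,2,3,3a,4,5,8,8a-octahydroazulen-4-ol | O[C@H]1CC(CO)=CC[C@]2(C)CC[C@@](O[Si](CC)(CC)CC)(C(C)C)[C@@H]12
F4 | step 12 | pyridinium sulfate monoester of the primary hydroxyl of F3 | O[C@H]1CC(COS(=O)(=O)[O-])=CC[C@]2(C)CC[C@@](O[Si](CC)(CC)CC)(C(C)C)[C@@H]12.c1cc[nH+]cc1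
F5 | step 12 | (3R,3aR,4S,8aS)-6,8a-dimethyl-3-(propan-2-yl)-3-[(triethylsilyl)oxy]-1,2,3,3a,4,5,8,8a-octahydroazulen-4-ol | O[C@H]1CC(C)=CC[C@]2(C)CC[C@@](O[Si](CC)(CC)CC)(C(C)C)[C@@H]12
F6 | step 12 | (3R,3aS,8aS)-6,8a-dimethyl-3-(propan-2-yl)-3-[(triethylsilyl)oxy]-2,3,3a,5,8,8a-hexahydroazulen-4(1H)-one | O=C1CC(C)=CC[C@]2(C)CC[C@@](O[Si](CC)(CC)CC)(C(C)C)[C@@H]12
F7 | step 12 | (3R,3aR,4R,8aS)-6,8a-dimethyl-3-(propan-2-yl)-3-[(triethylsilyl)oxy]-1,2,3,3a,4,5,8,8a-octahydroazulen-4-ol | O[C@@H]1CC(C)=CC[C@]2(C)CC[C@@](O[Si](CC)(CC)CC)(C(C)C)[C@@H]12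
F0 | step 3 | none | none
F8 | step 10 | methyl {(3R,8aS)-8a-methyl-3-(propan-2-yl)-3-[(triethylsilyl)oxy]-1,2,3,5,8,8a-hexahydroazulen-6-yl}methyl carbonate | COC(=O)OCC1=CC[C@]2(C)CC[C@@](O[Si](CC)(CC)CC)(C(C)C)C2=CC1
A1 | alternative 1 | (1R)-1-[(1R,2R,5S)-2-hydroxy-5-methyl-2-(propan-2-yl)-5-(prop-2-en-1-yl)cyclopentyl]-3-methylbut-3-en-1-ol | O[C@H](CC(C)=C)[C@@H]1[C@](O)(C(C)C)CC[C@@]1(C)CC=C
A2 | alternative 2 | (6S)-3,6-dimethyl-6-(4-methyl-3-oxopentyl)cyclohept-3-en-1-one | CC(C)C(=O)CC[C@@]1(C)CC=C(C)CC(=O)C1
A3 | alternative 3 | (3R,3aS,7aS)-3-hydroxy-5,7a-dimethyl-3-(propan-2-yl)-1,2,3,3a,7,7a-hexahydro-4H-inden-4-one | O=C1C(C)=CC[C@]2(C)CC[C@@](O)(C(C)C)[C@@H]12
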